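**Retrosynthetic overview**

1. Target 36 ⇐ 29 by late group changes only: C15 acetate, C8 ester, C14 oxidation. The lactone carbonyl C12 is carried as its O‑methyl lactol acetal and released last.
2. 29 ⇐ 26: the ten‑membered carbocycle is made by ring contraction of an 11‑membered thiacycle 1,1‑dioxide (S between C1 and C10) with loss of SO2 (Ramberg–Bäcklund), which creates the C1=C10 bond.
3. Enabling feature: in the ten‑membered ring, C1=C10 is flanked by the methylenes C2 and C9, so C1 and C10 can be held as two sp3 carbons bridged by SO2. With C12 at the acetal level, the C1–H and C10–H bonds are the only acidic ones.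
4. 26 ⇐ 24 ⇐ 18 + 22: S–C1 macro‑alkylation closes the 11‑membered ring. The ring‑cis C4=C5 bond comes from an E‑selective Wittig reaction at C5.
5. Stereotriad: C6 from butenolide 1, C7 by anti conjugate addition, C8 by allylboration. Ring order: five‑membered oxygen ring (from 1), then the 11‑membered thiacycle, then the ten‑membered carbocycle.

Key step: step 18

Remark: germacrane numbering of the target (C1–C15) is used for all intermediates; C10 (carbinol or thio centre) and the acetal carbon C12 are carried as epimer mixtures and left open in the SMILES because both centres are erased later; "ring‑cis" means that the two ring carbons flanking a ring double bond lie on the same side.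

**Route**

Step 1
Reactants: 1 (S)-5-(hydroxymethyl)furan-2(5H)-one
Product: 2 (S)-5-(trityloxymethyl)furan-2(5H)-one
Conditions: TrCl, pyridine, DMAP (cat.), CH2Cl2, rt
Reagents that add atoms: trityl chloride, ClC(c1ccccc1)(c1ccccc1)c1ccccc1
Why: Selective tritylation of the primary alcohol; the bulky trityloxymethyl group at C6 is the facial control element for step 2 and is designed to fall off in the acidic methanol of step 10.

Step 2
Reactants: 2 (S)-5-(trityloxymethyl)furan-2(5H)-one
Product: 3 (4R,5S)-5-(trityloxymethyl)-4-vinyldihydrofuran-2(3H)-one (C7 vinyl trans to the C6 substituent)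
Conditions: CH2=CHMgBr, CuBr·SMe2 (10 mol %), THF, −78 °C; aq. NH4Cl
Reagents that add atoms: vinylmagnesium bromide, C=C[Mg]Br
Why: Copper‑catalysed conjugate addition of the Grignard reagent to the butenolide occurs on the face anti to the C6 trityloxymethyl group, so C7 is set trans to C6 (substrate control), which is the trans ring fusion of the lactone in the target.

Step 3
Reactants: 3 (4R,5S)-5-(trityloxymethyl)-4-vinyldihydrofuran-2(3H)-one
Product: 5 (2S,3S)-5-oxo-2-(trityloxymethyl)tetrahydrofuran-3-carbaldehyde (C8 aldehyde), via secondary ozonide 4 (not isolated)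
Conditions: O3, CH2Cl2, −78 °C; then PPh3, −78 °C → rt
Reagents that add atoms: ozone, [O-][O+]=O
Why: Ozonolysis with reductive work‑up cleaves the only C=C bond to the C8 aldehyde without base, so the epimerisable C7 centre (whose trans arrangement is also the more stable one) is kept.

Step 4
Reactants: 5 (2S,3S)-5-oxo-2-(trityloxymethyl)tetrahydrofuran-3-carbaldehyde
Product: 7 (4R,5S)-4-[(1S)-1-hydroxybut-3-en-1-yl]-5-(trityloxymethyl)dihydrofuran-2(3H)-one (8S homoallylic alcohol), via borinate ester 6 (not isolated)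
Conditions: (−)-Ipc2B(allyl) [from (+)-α-pinene], Et2O, −78 °C; then NaBO3·4H2O, THF/H2O, 0 °C
Reagents that add atoms: (−)-B-allyldiisopinocampheylborane, C=CCB([C@@H]1C[C@@H]2C[C@H]([C@H]1C)C2(C)C)[C@@H]1C[C@@H]2C[C@H]([C@H]1C)C2(C)C
Why: Brown allylboration through a chair‑like six‑membered transition state: the (−)-Ipc2B reagent delivers allyl to the Si face of the aldehyde and sets 8S (reagent control, expected to reinforce the Felkin preference of C7), and the mild perborate work‑up avoids migration of the lactone onto the new hydroxyl.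

Step 5
Reactants: 7 8S homoallylic alcohol
Product: 8 C8 tert-butyldimethylsilyl ether of 7
Conditions: TBSOTf, 2,6-lutidine, CH2Cl2, −78 °C
Reagents that add atoms: tert-butyldimethylsilyl triflate, CC(C)(C)[Si](C)(C)OS(=O)(=O)C(F)(F)F
Why: Fast low‑temperature silylation caps the C8 hydroxyl before it can translactonise onto C12 and differentiates it from the hydroxyls made in step 6.

Step 6
Reactants: 8 C8 silyl ether with terminal C10=C14 alkene
Product: 9 C10,C14-diol (both C10 epimers)
Conditions: OsO4 (2 mol %), NMO, acetone/H2O, rt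
Reagents that add atoms: N-methylmorpholine N-oxide, C[N+]1([O-])CCOCC1; water, O
Why: Upjohn dihydroxylation of the only alkene; the C10 configuration is irrelevant because C10 ends as an sp2 carbon.

Step 7
Reactants: 9 C10,C14-diol
Product: 10 C14 tert-butyldiphenylsilyl ether with free C10 hydroxyl
Conditions: TBDPSCl, imidazole, CH2Cl2, 0 °C
Reagents that add atoms: tert-butyldiphenylsilyl chloride, CC(C)(C)[Si](Cl)(c1ccccc1)c1ccccc1
Why: Silylation with the bulky chlorosilane is selective for the primary C14 hydroxyl over the secondary C10 hydroxyl, and the resulting ether survives every later acidic methanol treatment.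

Step 8
Reactants: 10 lactone with free C10 hydroxyl
Product: 13 α-methylene lactone (C11=C13) with free C10 hydroxyl, via Mannich base 11 (not isolated), via ammonium iodide 12 (not isolated)
Conditions: LiN(i-Pr)2 (2.5 equiv), THF, −78 °C; Me2N=CH2+ I−, −78 °C → rt; then MeI, MeOH, rt; then aq. NaHCO3, CH2Cl2
Reagents that add atoms: N,N-dimethylmethyleneiminium iodide (Eschenmoser's salt), C[N+](C)=C.[I-]
Why: Eschenmoser methylenation: the lithium enolate of the lactone (the C10 alkoxide takes one equivalent of base) undergoes a Mannich reaction with the iminium salt anti to the C7 side chain, and exhaustive methylation followed by β‑elimination gives the exocyclic methylene, which removes the transient C11 stereocentre again.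

Step 9
Reactants: 13 α-methylene lactone with free C10 hydroxyl
Product: 14 C10 methanesulfonate
Conditions: MsCl, Et3N, CH2Cl2, 0 °C
Reagents that add atoms: methanesulfonyl chloride, CS(=O)(=O)Cl
Why: Mesylation of the only free hydroxyl prepares C10 for displacement by sulfur; triethylamine at 0 °C does not isomerise the α‑methylene lactone.

Step 10
Reactants: 14 C10 methanesulfonate
Product: 16 O-methyl lactol acetal at C12 with free C5 hydroxyl (both anomers), via lactol 15 (not isolated)
Conditions: i-Bu2AlH, CH2Cl2, −78 °C; then MeOH, CSA (5 mol %), 0 °C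
Reagents that add atoms: methanol, CO
Why: 1,2‑Reduction of the lactone and Fischer‑type acetalisation mask C12 as an O‑methyl acetal, which removes the enolisable Michael‑acceptor carbonyl before any sulfur or strong‑base chemistry; the same catalytic acid cleaves the trityl ether, while the hindered secondary silyl ether at C8, the primary TBDPS ether and the mesylate should survive these brief conditions.

Step 11
Reactants: 16 acetal with C10 methanesulfonate and free C5 hydroxyl
Product: 17 C10 thioacetate
Conditions: KSC(O)CH3, DMF, 60 °C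
Reagents that add atoms: potassium thioacetate, CC(=O)[S-].[K+]
Why: SN2 displacement of the secondary mesylate by thioacetate, a soft and weakly basic nucleophile, puts sulfur on C10 with inversion (configuration irrelevant); the primary C5 hydroxyl does not interfere.

Step 12
Reactants: 17 C10 thioacetate with free C5 hydroxyl
Product: 18 C5 aldehyde
Conditions: Dess–Martin periodinane, NaHCO3, CH2Cl2, 0 °C → rt
Reagents that add atoms: none
Why: Dess–Martin oxidation of the primary alcohol gives the α‑alkoxy aldehyde under buffered, non‑epimerising conditions that leave the thioester, acetal and silyl ethers untouched.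

Step 13
Reactants: 19 ethyl (triphenyl-λ5-phosphanylidene)acetate; 20 1-chloro-3-iodopropane
Product: 22 ethyl 5-chloro-2-(triphenyl-λ5-phosphanylidene)pentanoate, via phosphonium iodide 21 (not isolated)
Conditions: MeCN, reflux; then NaOH (aq.), CH2Cl2, 0 °C
Reagents that add atoms: none
Why: C‑Alkylation of the stabilised ylide at the iodide end of the dihalide gives the phosphonium salt, which is deprotonated to the α‑branched ylide; the chloride end is kept as the later electrophile at C1.

Step 14
Reactants: 18 C5 aldehyde; 22 ethyl 5-chloro-2-(triphenyl-λ5-phosphanylidene)pentanoate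
Product: 23 (E)-enoate with C4=C5 bond (C6 cis to C3), ethyl ester at C15 and chloride at C1
Conditions: CH2Cl2, rt → 40 °C
Reagents that add atoms: none
Why: Wittig olefination with the α‑branched ester‑stabilised ylide gives the E‑enoate, which places C6 cis to C3 (the ring‑cis C4=C5 geometry of the target) and trans to the ester carbon C15.

Step 15
Reactants: 23 (E)-enoate thioacetate
Product: 24 C10 thiol with C15 allylic alcohol and C1 chloride
Conditions: i-Bu2AlH (5 equiv), CH2Cl2, −78 °C; aq. KNaC4H4O6 work-up
Reagents that add atoms: none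
Why: i‑Bu2AlH reduces the conjugated ester to the C15 allylic alcohol and cleaves the thioacetate to the free thiol in the same operation, while the alkyl chloride, acetal and silyl ethers are not reduced at −78 °C.

Step 16
Reactants: 24 C10 thiol with C1 chloride
Product: 25 11-membered thiacycle (S between C1 and C10; ring atoms S, C1–C10)
Conditions: Cs2CO3, NaI (cat.), DMF, high dilution (slow addition), 50 °C
Reagents that add atoms: none
Why: Intramolecular S‑alkylation of the caesium thiolate at the primary C1 halide under high dilution closes the 11‑membered ring; the ring‑cis C4=C5 bond and the trans‑substituted five‑membered ring bring C1 near sulfur, the allylic alcohol is not deprotonated by carbonate, and both C10 epimers are carried on.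

Step 17
Reactants: 25 11-membered thiacycle
Product: 26 thiacycle 1,1-dioxide (sulfone)
Conditions: KHSO5 (as 2KHSO5·KHSO4·K2SO4), NaHCO3, MeOH/THF/H2O, 0 °C
Reagents that add atoms: potassium peroxymonosulfate, [K+].[O-]S(=O)(=O)OO
Why: Buffered peroxymonosulfate oxidises the sulfide to the sulfone much faster than it attacks the isolated C=C bonds and, unlike molybdate or tungstate peroxide systems, does not perform hydroxyl‑directed epoxidation next to the free C15 alcohol.

Step 18
Reactants: 26 thiacycle 1,1-dioxide
Product: 29 ten-membered carbocyclic diene with ring-cis C1=C10 and C4=C5 bonds (C15 OH, C14 OTBDPS, C8 OTBS, C12 acetal), via C1-bromo sulfone 27 (not isolated), via episulfone 28 (not isolated)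
Conditions: KOH/Al2O3, BrCF2CF2Br, t-BuOH/CH2Cl2, 0 °C → rt
Reagents that add atoms: none
Why: Ramberg–Bäcklund reaction with in situ halogenation: hydroxide on alumina deprotonates the sulfone at the unhindered C1 methylene, the carbanion takes bromine from BrCF2CF2Br to give 27, a second deprotonation at C10 closes the episulfone 28 by 1,3‑displacement (3‑exo‑tet), and cheletropic loss of SO2 leaves the C1=C10 bond while the 11‑membered thiacycle becomes the ten‑membered carbocycle. The closest known reactions are Ramberg–Bäcklund contractions of medium and large cyclic sulfones to cycloalkenes (strained cyclic enediynes, cyclophane dienes) and the same reaction of β‑alkoxy sulfones in exo‑glycal synthesis. No stereocentre is created, and both C10 epimers of 26 converge because C10 becomes sp2. The step needs the ring‑cis geometry (C2 and C9 on the same side): the episulfone is fused to a ten‑membered ring that already holds the ring‑cis C4=C5 bond and the trans‑fused five‑membered ring, so the cis‑fused episulfone should be both the kinetic and the less strained one, and SO2 extrusion is stereospecific. It also needs chemoselective α‑sulfonyl deprotonation: C12 is an O‑methyl acetal, so no enolisable carbonyl or Michael acceptor is present, the C1 carbanion has no β‑leaving group, and 3‑exo closure of the C10 carbanion should outrun loss of the poor silyloxide leaving group at C14. BrCF2CF2Br is chosen because its spent form is tetrafluoroethene and not a carbene that could add to the electron‑rich double bonds.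

Step 19
Reactants: 29 ten-membered diene with free C15 hydroxyl
Product: 30 C15 acetate
Conditions: Ac2O, pyridine, DMAP (cat.), CH2Cl2, 0 °C
Reagents that add atoms: acetic anhydride, CC(=O)OC(C)=O
Why: Acetylation of the only free hydroxyl gives the allylic acetate of the target.

Step 20
Reactants: 30 C15 acetate
Product: 31 C8 alcohol
Conditions: CSA (0.5 equiv), MeOH/CH2Cl2, rt
Reagents that add atoms: none
Why: Acid‑catalysed methanolysis removes the secondary TBS ether at C8, which is far more acid‑labile than the primary TBDPS ether at C14, while the acetal only exchanges with the solvent methanol.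

Step 21
Reactants: 31 C8 alcohol; 32 (S)-2-methylbutanoic acid
Product: 33 C8 (S)-2-methylbutanoate
Conditions: EDC·HCl, DMAP, CH2Cl2, 0 °C → rt
Reagents that add atoms: none
Why: Steglich esterification under carbodiimide activation at low temperature brings in the side‑chain stereocentre from the enantiopure acid without strong base, so its α‑centre should not epimerise.

Step 22
Reactants: 33 C8 (S)-2-methylbutanoate
Product: 34 C14 allylic alcohol
Conditions: HF·pyridine, pyridine/THF, 0 °C → rt
Reagents that add atoms: none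
Why: Buffered fluoride cleavage of the remaining silyl ether leaves both esters and the acetal intact.

Step 23
Reactants: 34 C14 allylic alcohol with C12 acetal
Product: 35 lactol (C12 hemiacetal, both anomers)
Conditions: AcOH/THF/H2O (3:1:1), rt
Reagents that add atoms: water, O
Why: Mild aqueous acid hydrolyses the allylic O‑methyl acetal through a stabilised oxocarbenium ion without touching the two esters.

Step 24
Reactants: 35 lactol
Product: 36 target, (6R,7R,8S)-15-acetoxy-8-[(S)-2-methylbutanoyloxy]-14-oxogermacra-1(10),4,11(13)-trien-12,6-olide with both ring double bonds ring-cis (1(10)E,4E by CIP)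
Conditions: MnO2 (excess), CH2Cl2, rt
Reagents that add atoms: none
Why: MnO2 oxidises both allylic positions in one operation, the primary C14 alcohol to the enal and the allylic lactol to the α‑methylene‑γ‑lactone, with no change at any stereocentre.

**Compound list**

1 | (S)-5-(hydroxymethyl)furan-2(5H)-one | O=C1C=C[C@@H](CO)O1 | starting material
2 | (S)-5-(trityloxymethyl)furan-2(5H)-one | O=C1C=C[C@@H](COC(c2ccccc2)(c2ccccc2)c2ccccc2)O1 | intermediate
3 | (4R,5S)-5-(trityloxymethyl)-4-vinyldihydrofuran-2(3H)-one | O=C1C[C@H](C=C)[C@@H](COC(c2ccccc2)(c2ccccc2)c2ccccc2)O1 | intermediate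
4 | secondary ozonide (1,2,4-trioxolane) of 3 | O=C1C[C@H](C2OCOO2)[C@@H](COC(c2ccccc2)(c2ccccc2)c2ccccc2)O1 | intermediate (not isolated)
5 | (2S,3S)-5-oxo-2-(trityloxymethyl)tetrahydrofuran-3-carbaldehyde | O=C1C[C@H](C=O)[C@@H](COC(c2ccccc2)(c2ccccc2)c2ccccc2)O1 | intermediate
6 | diisopinocampheylborinate of alcohol 7 | O=C1C[C@H]([C@@H](OB([C@@H]2C[C@@H]3C[C@H]([C@H]2C)C3(C)C)[C@@H]2C[C@@H]3C[C@H]([C@H]2C)C3(C)C)CC=C)[C@@H](COC(c2ccccc2)(c2ccccc2)c2ccccc2)O1 | intermediate (not isolated)
7 | (4R,5S)-4-[(1S)-1-hydroxybut-3-en-1-yl]-5-(trityloxymethyl)dihydrofuran-2(3H)-one | O=C1C[C@H]([C@@H](O)CC=C)[C@@H](COC(c2ccccc2)(c2ccccc2)c2ccccc2)O1 | intermediate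
8 | C8 TBS ether of 7 | O=C1C[C@H]([C@@H](O[Si](C)(C)C(C)(C)C)CC=C)[C@@H](COC(c2ccccc2)(c2ccccc2)c2ccccc2)O1 | intermediate
9 | C10,C14-diol (C10 epimers) | O=C1C[C@H]([C@@H](O[Si](C)(C)C(C)(C)C)CC(O)CO)[C@@H](COC(c2ccccc2)(c2ccccc2)c2ccccc2)O1 | intermediate
10 | C14 TBDPS ether with free C10 hydroxyl | O=C1C[C@H]([C@@H](O[Si](C)(C)C(C)(C)C)CC(O)CO[Si](c2ccccc2)(c2ccccc2)C(C)(C)C)[C@@H](COC(c2ccccc2)(c2ccccc2)c2ccccc2)O1 | intermediate
11 | C11 (dimethylaminomethyl) lactone (Mannich base) | O=C1C(CN(C)C)[C@H]([C@@H](O[Si](C)(C)C(C)(C)C)CC(O)CO[Si](c2ccccc2)(c2ccccc2)C(C)(C)C)[C@@H](COC(c2ccccc2)(c2ccccc2)c2ccccc2)O1 | intermediate (not isolated)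
12 | trimethylammonium iodide of 11 | O=C1C(C[N+](C)(C)C)[C@H]([C@@H](O[Si](C)(C)C(C)(C)C)CC(O)CO[Si](c2ccccc2)(c2ccccc2)C(C)(C)C)[C@@H](COC(c2ccccc2)(c2ccccc2)c2ccccc2)O1.[I-] | intermediate (not isolated)
13 | α-methylene lactone (C11=C13) with free C10 hydroxyl | O=C1C(=C)[C@H]([C@@H](O[Si](C)(C)C(C)(C)C)CC(O)CO[Si](c2ccccc2)(c2ccccc2)C(C)(C)C)[C@@H](COC(c2ccccc2)(c2ccccc2)c2ccccc2)O1 | intermediate
14 | C10 methanesulfonate of 13 | O=C1C(=C)[C@H]([C@@H](O[Si](C)(C)C(C)(C)C)CC(OS(C)(=O)=O)CO[Si](c2ccccc2)(c2ccccc2)C(C)(C)C)[C@@H](COC(c2ccccc2)(c2ccccc2)c2ccccc2)O1 | intermediate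
15 | α-methylene lactol (C12 hemiacetal) | OC1C(=C)[C@H]([C@@H](O[Si](C)(C)C(C)(C)C)CC(OS(C)(=O)=O)CO[Si](c2ccccc2)(c2ccccc2)C(C)(C)C)[C@@H](COC(c2ccccc2)(c2ccccc2)c2ccccc2)O1 | intermediate (not isolated)
16 | O-methyl lactol acetal with C10 mesylate and free C5 hydroxyl | COC1C(=C)[C@H]([C@@H](O[Si](C)(C)C(C)(C)C)CC(OS(C)(=O)=O)CO[Si](c2ccccc2)(c2ccccc2)C(C)(C)C)[C@@H](CO)O1 | intermediate
17 | C10 thioacetate with free C5 hydroxyl | COC1C(=C)[C@H]([C@@H](O[Si](C)(C)C(C)(C)C)CC(SC(C)=O)CO[Si](c2ccccc2)(c2ccccc2)C(C)(C)C)[C@@H](CO)O1 | intermediate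
18 | C5 aldehyde | COC1C(=C)[C@H]([C@@H](O[Si](C)(C)C(C)(C)C)CC(SC(C)=O)CO[Si](c2ccccc2)(c2ccccc2)C(C)(C)C)[C@@H](C=O)O1 | intermediate
19 | ethyl (triphenyl-λ5-phosphanylidene)acetate | CCOC(=O)C=P(c1ccccc1)(c1ccccc1)c1ccccc1 | starting material
20 | 1-chloro-3-iodopropane | ClCCCI | starting material
21 | (5-chloro-1-ethoxy-1-oxopentan-2-yl)triphenylphosphonium iodide | CCOC(=O)C(CCCCl)[P+](c1ccccc1)(c1ccccc1)c1ccccc1.[I-] | intermediate (not isolated)
22 | ethyl 5-chloro-2-(triphenyl-λ5-phosphanylidene)pentanoate | CCOC(=O)C(CCCCl)=P(c1ccccc1)(c1ccccc1)c1ccccc1 | intermediate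
23 | (E)-enoate (C4=C5, ring-cis sense) with C15 ethyl ester, C1 chloride, C10 thioacetate | COC1C(=C)[C@H]([C@@H](O[Si](C)(C)C(C)(C)C)CC(SC(C)=O)CO[Si](c2ccccc2)(c2ccccc2)C(C)(C)C)[C@@H](/C=C(/C(=O)OCC)CCCCl)O1 | intermediate
24 | C10 thiol with C15 allylic alcohol and C1 chloride | COC1C(=C)[C@H]([C@@H](O[Si](C)(C)C(C)(C)C)CC(S)CO[Si](c2ccccc2)(c2ccccc2)C(C)(C)C)[C@@H](/C=C(/CO)CCCCl)O1 | intermediate
25 | 11-membered thiacycle (S between C1 and C10) | C=C1C(OC)O[C@@H]2/C=C(/CO)CCCSC(CO[Si](c3ccccc3)(c3ccccc3)C(C)(C)C)C[C@H](O[Si](C)(C)C(C)(C)C)[C@@H]12 | intermediate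
26 | 11-membered thiacycle 1,1-dioxide | C=C1C(OC)O[C@@H]2/C=C(/CO)CCCS(=O)(=O)C(CO[Si](c3ccccc3)(c3ccccc3)C(C)(C)C)C[C@H](O[Si](C)(C)C(C)(C)C)[C@@H]12 | intermediate
27 | C1-bromo sulfone | C=C1C(OC)O[C@@H]2/C=C(/CO)CCC(Br)S(=O)(=O)C(CO[Si](c3ccccc3)(c3ccccc3)C(C)(C)C)C[C@H](O[Si](C)(C)C(C)(C)C)[C@@H]12 | intermediate (not isolated)
28 | episulfone (thiirane 1,1-dioxide across C1–C10) | C=C1C(OC)O[C@@H]2/C=C(/CO)CCC3C(CO[Si](c4ccccc4)(c4ccccc4)C(C)(C)C)(C[C@H](O[Si](C)(C)C(C)(C)C)[C@@H]12)S3(=O)=O | intermediate (not isolated)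
29 | ten-membered diene, ring-cis C1=C10 and C4=C5, free C15 hydroxyl | C=C1C(OC)O[C@@H]2/C=C(/CO)CC/C=C(/CO[Si](c3ccccc3)(c3ccccc3)C(C)(C)C)C[C@H](O[Si](C)(C)C(C)(C)C)[C@@H]12 | intermediate
30 | C15 acetate | C=C1C(OC)O[C@@H]2/C=C(/COC(C)=O)CC/C=C(/CO[Si](c3ccccc3)(c3ccccc3)C(C)(C)C)C[C@H](O[Si](C)(C)C(C)(C)C)[C@@H]12 | intermediate
31 | C8 alcohol | C=C1C(OC)O[C@@H]2/C=C(/COC(C)=O)CC/C=C(/CO[Si](c3ccccc3)(c3ccccc3)C(C)(C)C)C[C@H](O)[C@@H]12 | intermediate
32 | (S)-2-methylbutanoic acid | CC[C@H](C)C(=O)O | starting material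
33 | C8 (S)-2-methylbutanoate | C=C1C(OC)O[C@@H]2/C=C(/COC(C)=O)CC/C=C(/CO[Si](c3ccccc3)(c3ccccc3)C(C)(C)C)C[C@H](OC(=O)[C@@H](C)CC)[C@@H]12 | intermediate
34 | C14 allylic alcohol | C=C1C(OC)O[C@@H]2/C=C(/COC(C)=O)CC/C=C(/CO)C[C@H](OC(=O)[C@@H](C)CC)[C@@H]12 | intermediate
35 | lactol (C12 hemiacetal) | C=C1C(O)O[C@@H]2/C=C(/COC(C)=O)CC/C=C(/CO)C[C@H](OC(=O)[C@@H](C)CC)[C@@H]12 | intermediate
36 | target | C=C1C(=O)O[C@@H]2/C=C(/COC(C)=O)CC/C=C(/C=O)C[C@H](OC(=O)[C@@H](C)CC)[C@@H]12 | target

**Step count and risks**

Total step count: 24. Longest linear sequence: 23 steps (1 → 36 through steps 1–12 and 14–24; step 13 makes ylide 22).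

Steps most likely to fail:

Step 18 (ring contraction). The extrusion may give poor control of the new double‑bond geometry (trans‑cyclodecene isomer). The C10 carbanion may lose the C14 silyloxy group by β‑elimination, or the sulfone may be over‑brominated under the heterogeneous hydroxide conditions. The fallback separates halogenation from extrusion. It sets out from 26 and returns at 29. Kinetic lithiation at C1 with LiN(SiMe3)2 (2.2 equiv, the first equivalent being taken by the C15 hydroxyl) in THF at −78 °C, followed by chlorination with C2Cl6, should give the isolated C1-chloro sulfone F1; the halogen is thereby placed by directed metalation at the carbon that has no β‑leaving group. F1 is then treated with KOC(CH3)3 in THF at −78 → 0 °C, a homogeneous 1,3‑elimination whose base and temperature can be varied to steer the episulfone geometry, to give 29.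

Step 16 (macrocyclisation). Intermolecular S‑alkylation (oligomerisation) and oxidative disulfide formation may compete with ring closure. The fallback closes the 11‑membered ring at the C4=C5 bond instead of at sulfur. It sets out from 17 and returns at 25. Triethyl phosphonoacetate is alkylated (NaH, 1,3‑dibromopropane, THF) to ethyl 5-bromo-2-(diethoxyphosphoryl)pentanoate F2. The thioacetate of 17 is cleaved with K2CO3 in MeOH in the presence of F2, and the thiolate is alkylated at the primary bromide to give the open‑chain sulfide phosphonate F3. Oxidation of the C5 alcohol (SO3·pyridine, DMSO, i‑Pr2NEt) gives the aldehyde F4. An intramolecular Horner–Wadsworth–Emmons reaction (LiCl, DBU, MeCN, high dilution) closes the ring to the macrocyclic enoate F5. Reduction of F5 with i‑Bu2AlH gives 25.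

Step 20 (selective desilylation). Discrimination between the hindered secondary silyl ether at C8 and the primary one at C14 may be incomplete, and the allylic acetate or acetal may undergo acid‑promoted solvolysis. The fallback differentiates the two hydroxyls by chemoselective oxidation instead of by orthogonal silyl groups. It sets out from 30 and returns at 36. Both silyl ethers are removed with n‑Bu4NF buffered with AcOH in THF to give the C8,C14-diol F6. MnO2 oxidises only the allylic primary C14 alcohol to give the C14 enal with free C8 hydroxyl F7. Esterification of the remaining C8 alcohol with 32 (EDC·HCl, DMAP) gives the enal ester acetal F8. Aqueous acetic acid gives the enal lactol F9, and oxidation of the allylic lactol (MnO2, or Ag2CO3 on Celite) gives 36.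

Further compounds
F1 | step 18 | C1-chloro sulfone | C=C1C(OC)O[C@@H]2/C=C(/CO)CCC(Cl)S(=O)(=O)C(CO[Si](c3ccccc3)(c3ccccc3)C(C)(C)C)C[C@H](O[Si](C)(C)C(C)(C)C)[C@@H]12
F2 | step 16 | ethyl 5-bromo-2-(diethoxyphosphoryl)pentanoate | CCOC(=O)C(CCCBr)P(=O)(OCC)OCC
F3 | step 16 | open-chain sulfide phosphonate with free C5 hydroxyl | COC1C(=C)[C@H]([C@@H](O[Si](C)(C)C(C)(C)C)CC(SCCCC(C(=O)OCC)P(=O)(OCC)OCC)CO[Si](c2ccccc2)(c2ccccc2)C(C)(C)C)[C@@H](CO)O1
F4 | step 16 | sulfide phosphonate C5 aldehyde | COC1C(=C)[C@H]([C@@H](O[Si](C)(C)C(C)(C)C)CC(SCCCC(C(=O)OCC)P(=O)(OCC)OCC)CO[Si](c2ccccc2)(c2ccccc2)C(C)(C)C)[C@@H](C=O)O1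
F5 | step 16 | 11-membered thiacyclic enoate (C15 ethyl ester) | C=C1C(OC)O[C@@H]2/C=C(/C(=O)OCC)CCCSC(CO[Si](c3ccccc3)(c3ccccc3)C(C)(C)C)C[C@H](O[Si](C)(C)C(C)(C)C)[C@@H]12
F6 | step 20 | C8,C14-diol | C=C1C(OC)O[C@@H]2/C=C(/COC(C)=O)CC/C=C(/CO)C[C@H](O)[C@@H]12
F7 | step 20 | C14 enal with free C8 hydroxyl | C=C1C(OC)O[C@@H]2/C=C(/COC(C)=O)CC/C=C(/C=O)C[C@H](O)[C@@H]12
F8 | step 20 | C14 enal, C8 (S)-2-methylbutanoate, C12 acetal | C=C1C(OC)O[C@@H]2/C=C(/COC(C)=O)CC/C=C(/C=O)C[C@H](OC(=O)[C@@H](C)CC)[C@@H]12
F9 | step 20 | C14 enal lactol | C=C1C(O)O[C@@H]2/C=C(/COC(C)=O)CC/C=C(/C=O)C[C@H](OC(=O)[C@@H](C)CC)[C@@H]12
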